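The pitfall in these runs is to book each G that disappears as G taken up by E.

| flask | G | E | remark | time |
|---|---|---|---|---|
| birch | 20 mM | 90 mM (in portions, 3) | run made earlier; portions every 2.5 s |  |
| flask | 20 mM | 60.0 mM (in portions, 3) | the portions of E follow each other after 2.5 s, the first at the start | 5.0 min |

birch run (percent of the G charged)

| time / s | G / % | Z / % |
|---|---|---|
| 10.0 | 66.5 | 7.1 |
| 15.0 | 54.6 | 8.1 |
| 40.0 | 28.5 | 12.4 |
| 90.0 | 12.9 | 7.3 |

(readings scatter by 1 percentage point)



1. G at 5.0 min, in percent of the G charged
2. Z at 5.0 min, in percent of the G charged
3. Q at 5.0 min, in percent of the G charged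

In the birch run at 10.0 s, G has lost 33.5% of its charge while Z stands at 7.1%, and the reciprocal of [G] climbs roughly straight with time. This reckoning therefore assumes two routes for G: one through E, and one without E, second order in G. One selectivity factor folds the givens together: the rate of the E route over that of the other route, with [G] at its charge, here called B. Neglecting early Q, the share through E is 0.212, which gives B = 0.224 at a mean nominal [E] of 67.5 mM. The scatter of 1 percentage point carries straight into it.

Scaled to the flask's charge, B = 0.199. With [E], and so B, held at one value, while a fraction g of G remains the share through E is B/(B+g), so Z and Q together come to B ln((1+B)/(g+B)). The straight reciprocal line through the last birch reading, carried to 5.0 min, is taken for this flask and puts G at an estimated 4.25%, and the first pass gives 31.9%. Counting one E per G taken up, this reckoning takes 6.38 mM off [E], so B becomes 0.178 and Z plus Q 29.8%. One number was not enough: G needed the line, and the split between Z and Q stays open.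

The forecast differs, with G 7%, Z 13% and Q 80%, since for it “Q is the remainder”.

The flask gives G 4.73%, Z 4.10% and Q 21.8%.

    G + E → Z (k = 0.146 M⁻¹ s⁻¹)
    E + Z → Q (k = 0.417 M⁻¹ s⁻¹)
    2 G → L (k = 1.00 M⁻¹ s⁻¹)
    E → X (k = 0.00583 s⁻¹)

In the flask at 5.00 min, E stands at 13.1% of its charge, with 0.477 equiv per G charged in Z and Q and X at 42.6 mM. With the flask's G put back, B = 0.178 gives 29.4%, more than the 25.9% found in that flask. For the neighbouring flask with 50 mM of G, B falls to 0.0796, and one round through E with that flask's G brings it to 0.0671, which gives 16.7%; that flask holds 14.8% in Z and Q.

The numbers in the tables are simulated for an exercise.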